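**Plan**

Numbering: ring D (quinone) is C1(=O), C2(OMe), C3(H), C4(=O), C5(O–ring C), C6(CH2CH2–ring A). Ring A is the para-phenylene, ring B the phenol ring, ring C the meta-phenylene. The 18-membered macrocycle contains only the C5=C6 edge of ring D.
Enabling feature: the edge C5(OAr)=C6(alkyl) lies between the carbonyl carbons C4 and C1, so C4–C5=C6–C1 plus a C1–C4 bond is a 3-alkyl-4-aryloxycyclobutenedione, and the outer edge C2(OMe)=C3H is a 2-methoxyvinyl unit. The aryloxy oxygen on C5 makes C1=O a vinylogous ester and leaves C4=O as the only ketone-like carbonyl.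
Retrosynthetic cuts: C1–C2 (6π closure) and C3–C4 (vinyllithium addition) in ring D, then O–C5 (macrocyclic vinylogous ester), C6–CH2 (organolithium plus squarate), ring C–CH2 (B-alkyl Suzuki–Miyaura) and ring A–O (Ullmann).
Forward order: rings A, B and C are bought. A–O–B is joined first, then the B–C bridge, then the four-membered helper ring is put on the ring A arm. The macrocycle closes at O–C5, ring D is made last by enlarging the four-membered ring by the two vinyl carbons, and the benzyl group on ring B is removed at the end.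
Stereochemistry: the target has no stereocentre. The carbinol centre made in step 9 is racemic and, like the Z-enol ether geometry, is erased on aromatisation.

Key step: step 10

Assumption: the macrocycle is taken as conformationally mobile, so no planar or axial chirality has to be controlled, and di-tert-butyl squarate is taken as a catalogue compound.

**Route**

Step 1
Reactants: 1 4-(benzyloxy)-3-hydroxybenzaldehyde; 2 2-(4-iodophenyl)ethanol
Product: 3 4-(benzyloxy)-3-[4-(2-hydroxyethyl)phenoxy]benzaldehyde
Conditions: CuI (10 mol %), picolinic acid (20 mol %), K3PO4, DMSO, 90 °C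
Reagents that add atoms: none
Why: Ligand-accelerated Ullmann diaryl ether synthesis, in which only the phenoxide and not the aliphatic alcohol is arylated by the aryl iodide, and the non-enolisable aldehyde is inert to K3PO4.

Step 2
Reactants: 3 4-(benzyloxy)-3-[4-(2-hydroxyethyl)phenoxy]benzaldehyde
Product: 4 2-{4-[2-(benzyloxy)-5-vinylphenoxy]phenyl}ethanol
Conditions: MePPh3Br (2.5 equiv), KOtBu (2.5 equiv), THF, 0 °C to rt
Reagents that add atoms: methyltriphenylphosphonium bromide, C[P+](c1ccccc1)(c1ccccc1)c1ccccc1.[Br-]
Why: Wittig methylenation of a non-enolisable aryl aldehyde, in which the excess ylide only deprotonates the free alcohol, and the alcohol returns on work-up.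

Step 3
Reactants: 5 3-bromophenol
Product: 6 (3-bromophenoxy)triisopropylsilane
Conditions: TIPSCl, imidazole, DMF, rt
Reagents that add atoms: triisopropylsilyl chloride, CC(C)[Si](Cl)(C(C)C)C(C)C
Why: Standard imidazole-promoted O-silylation, and the triisopropylsilyl aryl ether should outlast aqueous phosphate, t-BuLi and TFA in steps 4 to 6 yet still answer to fluoride in step 7.

Step 4
Reactants: 4 2-{4-[2-(benzyloxy)-5-vinylphenoxy]phenyl}ethanol; 6 (3-bromophenoxy)triisopropylsilane
Product: 8 A–B–C alcohol 2-{4-[2-(benzyloxy)-5-(2-{3-[(triisopropylsilyl)oxy]phenyl}ethyl)phenoxy]phenyl}ethanol, via bis-9-BBN borane 7 (not isolated)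
Conditions: 9-BBN (2.2 equiv), THF, 0 °C to rt; then 6, PdCl2(dppf) (5 mol %), 3 M aq K3PO4, DMF, 50 °C
Reagents that add atoms: none
Why: Anti-Markovnikov hydroboration of the styrene followed by B-alkyl Suzuki–Miyaura coupling forms the ring C–CH2 bond and thus the saturated B–C bridge directly, so no hydrogenation endangers the benzyl ether, and the second equivalent of 9-BBN is held by the alcohol as a borinate that hydrolyses on work-up.

Step 5
Reactants: 8 A–B–C alcohol
Product: 9 A–B–C primary iodide
Conditions: I2, PPh3, imidazole, CH2Cl2, 0 °C to rt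
Reagents that add atoms: iodine, II
Why: Appel-type iodination (Garegg–Samuelsson conditions) converts the primary alcohol by SN2 displacement of the alkoxyphosphonium ion under near-neutral conditions that spare both phenol protecting groups.

Step 6
Reactants: 9 A–B–C primary iodide; 10 di-tert-butyl squarate (3,4-di-tert-butoxycyclobut-3-ene-1,2-dione)
Product: 13 seco acid 3-(2-arylethyl)-4-hydroxycyclobut-3-ene-1,2-dione, via 2-arylethyllithium 11 (not isolated), via squarate adduct 12 (not isolated)
Conditions: t-BuLi (2.1 equiv), Et2O/pentane, −78 °C; then 10, THF, −78 °C; aq NH4Cl; then TFA, CH2Cl2, 0 °C to rt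
Reagents that add atoms: none
Why: Lithium–iodine exchange on a primary iodide outruns elimination and benzylic deprotonation at −78 °C, the alkyllithium adds 1,2 to one squarate carbonyl (new C6–CH2 bond), and acid ionises the tertiary carbinol with 1,3-carbonyl transposition and loss of both tert-butyl groups, which is the established squarate route to 3-alkyl-4-hydroxycyclobutenediones.

Step 7
Reactants: 13 seco acid
Product: 15 macrocyclic 3-alkyl-4-aryloxycyclobutenedione, via chlorocyclobutenedione 14 (not isolated)
Conditions: (COCl)2, cat. DMF, CH2Cl2, 0 °C to rt, evaporate; then syringe-pump addition over 12 h to CsF (5 equiv), cat. 18-crown-6, MeCN, 40 °C, final 1 mM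
Reagents that add atoms: none
Why: The hydroxycyclobutenedione is a vinylogous carboxylic acid and gives its chloride with the Vilsmeier reagent, and fluoride then unmasks the ring C phenoxide only in the dilute receiving flask, where addition–elimination at C5 (the known esterification of chlorocyclobutenediones by phenols, run intramolecularly) closes the 18-membered ring while the benzyl ether keeps the ring B oxygen silent.

Step 8
Reactants: 16 methyl vinyl ether
Product: 18 (Z)-1-bromo-2-methoxyethene, via 1,2-dibromo-1-methoxyethane 17 (not isolated)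
Conditions: Br2, CH2Cl2, −78 °C; then PhNEt2, 95 °C, distil
Reagents that add atoms: bromine, BrBr
Why: Electrophilic bromine addition to the enol ether and amine-induced loss of HBr through the activated α-bromo ether should give mainly the Z-bromo enol ether, as known for the ethyl analogue, and distillation should remove the E isomer.

Step 9
Reactants: 15 macrocyclic 3-alkyl-4-aryloxycyclobutenedione; 18 (Z)-1-bromo-2-methoxyethene
Product: 20 macrocyclic 4-hydroxy-4-[(Z)-2-methoxyvinyl]cyclobutenone (racemic), via (Z)-2-methoxyvinyllithium 19 (not isolated)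
Conditions: 18 (1.5 equiv), t-BuLi (3.0 equiv), Et2O, −78 °C; then 15, THF, −78 °C; aq NH4Cl at −78 °C; used crude
Reagents that add atoms: none
Why: Bromine–lithium exchange proceeds with retention to the chelation-stabilised Z-2-alkoxyvinyllithium, which adds 1,2 to C4=O because C1=O is deactivated as the vinylogous ester carbonyl of the C5 aryloxy group, the regiochemistry known for 3-alkyl-4-alkoxycyclobutenediones, and the new carbinol centre is racemic and is lost in step 10.

Step 10
Reactants: 20 macrocyclic 4-hydroxy-4-[(Z)-2-methoxyvinyl]cyclobutenone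
Product: 24 O-benzyl quinone, via dienylketene 21 (not isolated), via cyclohexadienone 22 (not isolated), via hydroquinone 23 (not isolated)
Conditions: toluene (5 mM, degassed, base-washed glass), 110 °C; then Ag2O, Na2SO4, rt
Reagents that add atoms: none
Why: Heating opens the cyclobutenone by conrotatory 4π electrocyclic cleavage of the C1–C4 bond, in which the donor hydroxyl on C4 rotates outward and the methoxyvinyl arm therefore inward, giving dienylketene 21 with C2 next to the ketene carbon C1. Ring D then closes by a disrotatory 6π electrocyclisation that forms the C1–C2 bond (all-carbon six-membered ring, with the 18-membered ring a spectator anchored at C5 and C6), cyclohexadienone 22 enolises to hydroquinone 23, and Ag2O takes 23 to quinone 24. The closest known reaction type is the Moore–Liebeskind ring expansion of 4-alkenyl-4-hydroxycyclobutenones, used here as a four-to-six enlargement of a helper ring that already sits in the macrocycle. The only new stereocentre, C2 of 22, is transient and is erased on enolisation together with the carbinol centre and the Z geometry of 20. Regiochemistry is inherited and not decided here: C3 is bonded to C4, the neighbour of C5(OAr), so the methoxy carbon C2 can only end up next to C1 and thus across from C5, which is the 2-methoxy-5-aryloxy-6-alkyl pattern. The step needs outward rotation of the hydroxyl (inward rotation would let the hydroxyl capture the ketene as a butenolide) and ring closure faster than outside capture of the ketene, and these are secured by the donor hydroxyl, by the macrocycle that holds the C6–C5 bond s-cis, and by a dilute, aprotic, acid-free medium that also protects the enol ether.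

Step 11
Reactants: 24 O-benzyl quinone
Product: 26 target CNP0332646.0, via leuco hydroquinone 25 (not isolated)
Conditions: H2 (1 atm), Pd/C, EtOAc, rt; filter under Ar; then air, rt
Reagents that add atoms: none
Why: Hydrogenolysis of the aryl benzyl ether over Pd/C also reduces the quinone reversibly to the hydroquinone, and the electron-rich hydroquinone should autoxidise in air back to the quinone while the isolated phenol of ring B is not touched.

**Compound list**

1 | 4-(benzyloxy)-3-hydroxybenzaldehyde (ring B) | O=Cc1ccc(OCc2ccccc2)c(O)c1 | starting material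
2 | 2-(4-iodophenyl)ethanol (ring A) | OCCc1ccc(I)cc1 | starting material
3 | 4-(benzyloxy)-3-[4-(2-hydroxyethyl)phenoxy]benzaldehyde | O=Cc1ccc(OCc2ccccc2)c(Oc2ccc(CCO)cc2)c1 | intermediate
4 | 2-{4-[2-(benzyloxy)-5-vinylphenoxy]phenyl}ethanol | C=Cc1ccc(OCc2ccccc2)c(Oc2ccc(CCO)cc2)c1 | intermediate
5 | 3-bromophenol (ring C) | Oc1cccc(Br)c1 | starting material
6 | (3-bromophenoxy)triisopropylsilane | CC(C)[Si](Oc1cccc(Br)c1)(C(C)C)C(C)C | intermediate
7 | bis-9-BBN borane: B-alkyl-9-BBN at the former vinyl terminus of 4, alcohol held as its 9-BBN borinate | C(Cc1ccc(OCc2ccccc2)c(Oc2ccc(CCOB3C4CCCC3CCC4)cc2)c1)B1C2CCCC1CCC2 | intermediate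
8 | A–B–C alcohol, 2-{4-[2-(benzyloxy)-5-(2-{3-[(triisopropylsilyl)oxy]phenyl}ethyl)phenoxy]phenyl}ethanol | OCCc1ccc(Oc2cc(CCc3cccc(O[Si](C(C)C)(C(C)C)C(C)C)c3)ccc2OCc2ccccc2)cc1 | intermediate
9 | A–B–C primary iodide (OH of 8 replaced by I) | ICCc1ccc(Oc2cc(CCc3cccc(O[Si](C(C)C)(C(C)C)C(C)C)c3)ccc2OCc2ccccc2)cc1 | intermediate
10 | di-tert-butyl squarate | CC(C)(C)OC1=C(OC(C)(C)C)C(=O)C1=O | starting material
11 | 2-arylethyllithium from 9 | [Li]CCc1ccc(Oc2cc(CCc3cccc(O[Si](C(C)C)(C(C)C)C(C)C)c3)ccc2OCc2ccccc2)cc1 | intermediate
12 | squarate adduct, 4-(2-arylethyl)-2,3-di-tert-butoxy-4-hydroxycyclobut-2-en-1-one (racemic) | CC(C)(C)OC1=C(OC(C)(C)C)C(O)(CCc2ccc(Oc3cc(CCc4cccc(O[Si](C(C)C)(C(C)C)C(C)C)c4)ccc3OCc3ccccc3)cc2)C1=O | intermediate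
13 | seco acid, 3-(2-arylethyl)-4-hydroxycyclobut-3-ene-1,2-dione | OC1=C(CCc2ccc(Oc3cc(CCc4cccc(O[Si](C(C)C)(C(C)C)C(C)C)c4)ccc3OCc3ccccc3)cc2)C(=O)C1=O | intermediate
14 | 3-(2-arylethyl)-4-chlorocyclobut-3-ene-1,2-dione | ClC1=C(CCc2ccc(Oc3cc(CCc4cccc(O[Si](C(C)C)(C(C)C)C(C)C)c4)ccc3OCc3ccccc3)cc2)C(=O)C1=O | intermediate
15 | macrocyclic cyclobutenedione (18-membered ring, ring C oxygen on C5, ring A ethylene arm on C6, ring B as benzyl ether) | O=C1C(=O)C2=C1CCc1ccc(cc1)Oc1cc(ccc1OCc1ccccc1)CCc1cccc(c1)O2 | intermediate
16 | methyl vinyl ether | COC=C | starting material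
17 | 1,2-dibromo-1-methoxyethane | COC(Br)CBr | intermediate
18 | (Z)-1-bromo-2-methoxyethene | CO/C=C\Br | intermediate
19 | (Z)-2-methoxyvinyllithium | CO/C=C\[Li] | intermediate
20 | macrocyclic 4-hydroxy-4-[(Z)-2-methoxyvinyl]cyclobutenone (carbinol at C4, racemic) | O=C1C(O)(/C=C\OC)C2=C1CCc1ccc(cc1)Oc1cc(ccc1OCc1ccccc1)CCc1cccc(c1)O2 | intermediate
21 | macrocyclic dienylketene O=C1=C6–C5=C4(OH)–C3H=C2H(OMe), vinyl arm on the ketene side | O=C=C1CCc2ccc(cc2)Oc2cc(ccc2OCc2ccccc2)CCc2cccc(c2)O/C1=C(O)/C=C\OC | intermediate
22 | cyclohexa-2,4-dienone with sp3 C2(H)(OMe) (racemic) | COC1C=C(O)C2=C(CCc3ccc(cc3)Oc3cc(ccc3OCc3ccccc3)CCc3cccc(c3)O2)C1=O | intermediate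
23 | hydroquinone of ring D, ring B as benzyl ether | COc1cc(O)c2c(CCc3ccc(cc3)Oc3cc(ccc3OCc3ccccc3)CCc3cccc(c3)O2)c1O | intermediate
24 | O-benzyl quinone (target with ring B phenol benzylated) | COC1=CC(=O)C2=C(CCc3ccc(cc3)Oc3cc(ccc3OCc3ccccc3)CCc3cccc(c3)O2)C1=O | intermediate
25 | leuco hydroquinone of the target | COc1cc(O)c2c(CCc3ccc(cc3)Oc3cc(ccc3O)CCc3cccc(c3)O2)c1O | intermediate
26 | CNP0332646.0 | COC1=CC(=O)C2=C(CCc3ccc(cc3)Oc3cc(ccc3O)CCc3cccc(c3)O2)C1=O | target

**Step count and risks**

Total step count: 11. Longest linear sequence: 9 steps (1, 2, 4, 5, 6, 7, 9, 10, 11).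

**Step 7.** Intermolecular etherification may outrun ring closure and give oligomers. Adventitious water may hydrolyse the vinylogous acid chloride, or desilylation may be too slow to keep the phenoxide concentration matched to the addition rate.

The fallback sets out from 4 and comes back at 15. It makes the O–C5 bond between two separate molecules and closes the macrocycle at the B–C bridge by olefin metathesis.
- Alcohol 4 is treated with CBr4 and PPh3 to give 1-(benzyloxy)-2-[4-(2-bromoethyl)phenoxy]-4-vinylbenzene F1.
- Mg in THF gives the 2-arylethylmagnesium bromide F2, which leaves the styrene alone.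
- Addition to dimethyl squarate at −78 °C and an NH4Cl quench give the 2,3-dimethoxy-4-hydroxycyclobutenone adduct F3.
- TFAA followed by aq NaHCO3 gives the 3-alkyl-4-methoxycyclobutenedione F4.
- LiOH in aqueous THF gives the lithium 3-alkyl-cyclobutenedion-4-olate F5, kept as the salt so that no strong acid meets the electron-rich styrene.
- (COCl)2 gives the 3-alkyl-4-chlorocyclobutenedione F6.
- 3-Vinylphenol and Et3N give the bis-styrene aryloxycyclobutenedione F7.
- Second-generation Grubbs catalyst at 1 mM in toluene gives the macrocyclic stilbene cyclobutenedione F8.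
- Diimide from KO2CN=NCO2K and AcOH in THF should saturate only the disubstituted alkene and give 15.

**Step 9.** The vinyllithium may attack C5 and expel the ring C phenoxide, which opens the macrocycle. It may instead deprotonate the C6–CH2 group, or lose LiOMe before it adds.

The fallback sets out from 15 and comes back at 20, using the Arens–van Dorp sequence.
- Chloroacetaldehyde dimethyl acetal and LiNEt2 give lithium methoxyacetylide F9, a slimmer, far less basic and thermally robust nucleophile.
- It is added to C4=O at −78 °C to give the macrocyclic 4-hydroxy-4-(methoxyethynyl)cyclobutenone F10.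
- Semihydrogenation at rt over Pd/CaCO3 poisoned with Pb(OAc)2 (Lindlar catalyst) with quinoline gives the Z-enol ether 20.

**Step 10.** The tertiary, doubly allylic carbinol may ionise or the enol ether may hydrolyse before the ring opens. The free hydroxyl or traces of water may capture the ketene, or the 6π closure may be slowed by the Z-methoxy group that points towards the closing termini.

The fallback sets out from 15 and 19 and comes back at 23. It changes the substrate class to the O-silylated carbinol, so no free hydroxyl is present during the cascade.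
- The lithium alkoxide formed on addition of 19 to 15 is trapped in the flask with TMSCl to give the macrocyclic 4-(trimethylsilyloxy)-4-[(Z)-2-methoxyvinyl]cyclobutenone F11.
- Thermolysis in toluene or p-xylene gives the ring D 4-(trimethylsilyloxy)phenol F12.
- Aqueous citric acid in THF removes the silyl group to give 23, which is oxidised with Ag2O as in step 10.

**Further compounds**

F1 | step 7 | 1-(benzyloxy)-2-[4-(2-bromoethyl)phenoxy]-4-vinylbenzene | C=Cc1ccc(OCc2ccccc2)c(Oc2ccc(CCBr)cc2)c1
F2 | step 7 | 2-arylethylmagnesium bromide from F1 | C=Cc1ccc(OCc2ccccc2)c(Oc2ccc(CC[Mg]Br)cc2)c1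
F3 | step 7 | 2,3-dimethoxy-4-hydroxycyclobutenone adduct (racemic) | COC1=C(OC)C(O)(CCc2ccc(Oc3cc(C=C)ccc3OCc3ccccc3)cc2)C1=O
F4 | step 7 | 3-alkyl-4-methoxycyclobutenedione | COC1=C(CCc2ccc(Oc3cc(C=C)ccc3OCc3ccccc3)cc2)C(=O)C1=O
F5 | step 7 | lithium 3-alkyl-cyclobutenedion-4-olate | [Li+].[O-]C1=C(CCc2ccc(Oc3cc(C=C)ccc3OCc3ccccc3)cc2)C(=O)C1=O
F6 | step 7 | 3-alkyl-4-chlorocyclobutenedione | ClC1=C(CCc2ccc(Oc3cc(C=C)ccc3OCc3ccccc3)cc2)C(=O)C1=O
F7 | step 7 | bis-styrene aryloxycyclobutenedione | C=Cc1cccc(OC2=C(CCc3ccc(Oc4cc(C=C)ccc4OCc4ccccc4)cc3)C(=O)C2=O)c1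
F8 | step 7 | macrocyclic stilbene cyclobutenedione (alkene geometry not controlled) | O=C1C(=O)C2=C1CCc1ccc(cc1)Oc1cc(ccc1OCc1ccccc1)C=Cc1cccc(c1)O2
F9 | step 9 | lithium methoxyacetylide | COC#C[Li]
F10 | step 9 | macrocyclic 4-hydroxy-4-(methoxyethynyl)cyclobutenone (racemic) | O=C1C(O)(C#COC)C2=C1CCc1ccc(cc1)Oc1cc(ccc1OCc1ccccc1)CCc1cccc(c1)O2
F11 | step 10 | macrocyclic 4-(trimethylsilyloxy)-4-[(Z)-2-methoxyvinyl]cyclobutenone (racemic) | O=C1C(O[Si](C)(C)C)(/C=C\OC)C2=C1CCc1ccc(cc1)Oc1cc(ccc1OCc1ccccc1)CCc1cccc(c1)O2
F12 | step 10 | ring D 4-(trimethylsilyloxy)phenol | COc1cc(O[Si](C)(C)C)c2c(CCc3ccc(cc3)Oc3cc(ccc3OCc3ccccc3)CCc3cccc(c3)O2)c1O
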